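Readings and results are simulated with made-up constants, and the scatter is random.

Answer 3 questions on the green flask, the one followed so far, at the time asked: how much target, open intermediate and substrate it then holds.

| flask | substrate | partner | remark | time |
|---|---|---|---|---|
| green | 0.40 M | 0.28 M | the very flask that is asked about, followed so far |  |
| ochre | 0.27 M | 0.28 M | run made earlier |  |
| flask | 0.40 M | 0.280 M |  | 4.0 h |

* target present at 4.0 h, in percent of the substrate charged
* open intermediate present at 4.0 h, in percent of the substrate charged
* substrate present at 4.0 h, in percent of the substrate charged

green run (percent of the substrate charged)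

| time / min | target / % | open intermediate / % | substrate / % |
|---|---|---|---|
| 12.0 | 3 | 5 | 91 |
| 25.0 | 10 | 7 | 83 |
| 40.0 | 22 | 8 | 71 |
| 50.0 | 29 | 7 | 66 |
| 60.0 | 31 | 7 | 60 |
| 80.0 | 43 | 5 | 49 |

ochre run (percent of the substrate charged)

| time / h | target / % | open intermediate / % | substrate / % |
|---|---|---|---|
| 0.200 | 0 | 8 | 89 |
| 0.500 | 18 | 6 | 76 |
| 1.00 | 35 | 4 | 62 |
| 1.50 | 48 | 3 | 44 |
| 2.00 | 61 | 3 | 37 |
| 3.00 | 73 | 0 | 24 |

(each reading ± 1.5 percentage points)

- a reading or a percentage of target counts all its forms, free or not

Read the charges first: partner is 0.28 M in both runs, so green holds less partner than substrate, but ochre holds more. Follow one substrate molecule and suppose that it needs one partner to become target, which gives the partner ceiling, partner charged over substrate charged, the most target that partner as limiting reagent allows, 70.0% for green, while in ochre the same ratio is 104%, so that there substrate is the limiting reagent. But the readings do not test this supposition, since green's last target, 43%, stands below its ceiling, and so does ochre's last, 73%. Extend green's straight climb from 22% to 43%, and it meets the ceiling at 2.19 h, earlier than the 4.0 h asked. So commit to target near the ceiling, with about 30.0% of the substrate charged standing outside target, as substrate and open intermediate as far as the readings show. The forecast, which reads that partner “caps target at 70% if partner is consumed”, gives target 72%, open intermediate 8% and substrate 15%, putting target above the ceiling, where this reckoning stays at it.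

The flask gives target 68.3%, open intermediate 12.1% and substrate 16.7%.

    partner + target ⇌ idle adduct, settled at all times (K = 9.30 M⁻¹)
    open intermediate + second intermediate → target (k = 49.5 M⁻¹ h⁻¹)
    partner → second intermediate (k = 2.43 h⁻¹)
    substrate ⇌ open intermediate (K = 1.40, k = 0.538 h⁻¹)
    substrate + open intermediate → side product (k = 0.303 M⁻¹ h⁻¹)

Green stands 1.7 percentage points below its ceiling, with 0.40% of its partner left. Now cut the partner in the same flask to 0.070 M: the ceiling becomes 17.5%, and at 4.00 h that neighbour holds target 17.5%, with 0.085% of its partner left, open intermediate 39.2%, substrate 30.8% and side product 12.6%.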